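0.183 is the number to start from: in the north-west reading at 40.0 h, c(target) formed over c(reagent) charged, which I call the reagent yield.

| setting | east | south | north-west | cedar | birch | alder | oak | larch | ash |
|---|---|---|---|---|---|---|---|---|---|
| starting material | 0.010 M | 0.010 M | 0.010 M | 0.0060 M | 0.010 M | 0.010 M | 0.010 M | 0.010 M | 0.010 M |
| reagent | 0.0048 M | 0.026 M | 0.012 M | 0.0120 M | 0.0120 M | 0.00600 M | 0.0200 M | 0.00400 M | 0.0120 M |
| free catalyst | 0.50 mM | 0.50 mM | 1.1 mM | 0.80 mM | 0.80 mM | 2.0 mM | 1.5 mM | 1.5 mM | 0.50 mM |
| remark | run made earlier | run made earlier | run made earlier |  |  |  |  |  |  |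
| time |  |  |  | 3.0 d | 3.0 d | 3.0 d | 3.0 d | 3.0 d | 3.0 d |

- east (time / h: target / %): 10.0: 1; 20.0: 4; 25.0: 3; 40.0: 7
- south (time / h: target / %): 3.00: 2; 6.00: 6; 15.0: 11; 40.0: 26
- north-west (time / h: target / %): 10.0: 8; 20.0: 13; 25.0: 14; 40.0: 22

(standard deviation of a reading: 1.5 percentage points)



- the flasks put in order of amount of target, in percent of the starting material charged, best first, at 3.0 d (cedar / birch / alder / oak / larch / ash)
- the amount of target, in percent of the starting material charged of the flask you put first, at 3.0 d
- the amount of target, in percent of the starting material charged of the flask you put last, at 3.0 d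

Why divide by the reagent? East and south share their catalyst, and from east to south the reagent rises 5.42 times while target at the last reading rises 3.71 times. So south's yield reads 0.100 against east's 0.146, and east's reading of 7% carries a scatter of 1.5 percentage points.

And the catalyst? North-west holds 2.20 times south's catalyst but shows 1.83 times its yield, less than in proportion. The two runs differ in reagent as well, so that is a reading, and a thin one.

How does time enter? North-west climbs from 8% to 22% between 10.0 h and 40.0 h, a power of 0.730 in time, so in these readings north-west's target grows more slowly than time. Carried to 3.0 d with that same power, my estimate of north-west's yield is 0.282 and of south's 0.154.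

But oak, larch and alder hold more catalyst than north-west , and no run varied the starting material. What do you do? I guess openly. I freeze 0.282 for those three flasks, 0.154 for ash, and the midpoint 0.218 for birch and cedar, and I take c(target) to be independent of c(starting material). Percent of the charge is then yield times c(reagent)/c(starting material). My reckoning gives oak 56.3%, cedar 43.5%, birch 26.1%, ash 18.4%, alder 16.9%, larch 11.3%.

The forecast says oak > cedar > alder > birch > ash > larch, with oak at 62% (52% to 70%) and larch at 18% (14% to 23%), on a rate it calls “about first order in catalyst”. My oak and larch stand lower than the forecast's, and my alder falls below my ash, where the forecast has it above.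

The flasks give oak > cedar > birch > ash > alder > larch, with oak at 50.3% and larch at 9.12%.

    starting material + catalyst intermediate C → catalyst intermediate D (k = 24.0 L mol⁻¹ min⁻¹)
    reagent + free catalyst ⇌ catalyst intermediate A (K = 31.0 L mol⁻¹, k = 0.870 L mol⁻¹ min⁻¹)
    catalyst intermediate D → catalyst intermediate E (k = 0.0170 min⁻¹)
    catalyst intermediate B ⇌ by-product + catalyst intermediate C (K = 0.00380 M, k = 0.930 min⁻¹)
    catalyst intermediate A ⇌ catalyst intermediate B (K = 1.70, k = 0.0180 min⁻¹)
    target → over-reaction product (k = 2.60 × 10⁻⁷ min⁻¹)
    catalyst intermediate E → free catalyst + target (k = 0.0180 min⁻¹)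
    starting material + by-product → side product (k = 0.0140 L mol⁻¹ min⁻¹)
    2 free catalyst → spent catalyst (k = 2.40 L mol⁻¹ min⁻¹)

Oak's reagent yield came out at 0.251 and larch's at 0.228, against the 0.282 I had frozen for both. Now the neighbour: the flask oak left until 30 h, its charges unchanged. North-west's 0.183, carried back from 40.0 h with the power 0.730, gives a yield of 0.148, which means 29.7% of the starting material as target. That flask holds 33.6% of the starting material as target, a reagent yield of 0.168.

(The numbers in the tables were computed with constants of no real substance; noise was put on by code.)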